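With benzofuran numbering (O1; C2 attached to C1' of the syringyl ring; C3 carrying CH2OH; ring A = C3a to C7a, acrylic acid on C5, OMe on C7), everything rests on cutting C2–C1' and C3–C3a together. The feature used is the vicinal pair C2–C3: two neighbouring methine carbons with one aryl group on each, which is what an (E)-allyl ether C=C becomes after taking up two aryl groups from opposite faces. One palladium-catalysed conjunctive coupling makes both bonds and both stereocentres. Its precursor is the lithium ate complex of an (E)-3-silyloxypropenyl boronic ester with silylated syringyllithium, met by the ring A triflate; boron carries the hindered mac diol, not pinacol, to suppress direct Suzuki coupling.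

Key step: step 7

Assumption: the antipode of the ferrocenyl diphosphine written in step 7 is chosen by analogy with related conjunctive couplings; should it deliver the mirror-image boronate, the equally available (Sp,Sp) antipode is used instead.

**Step 1**
Reactants: 1 acenaphthoquinone
Product: 2 cis-1,2-dimethylacenaphthene-1,2-diol (mac diol, meso)
Conditions: AlMe3 (3 equiv), toluene, 0 °C to rt; 1 M aq HCl; recrystallisation
Reagents that add atoms: trimethylaluminium, C[Al](C)C
Why: Twofold 1,2-addition of a methyl organometallic to the vicinal diketone, in which the second methyl group should enter anti to the bulky aluminium alkoxide of the first adduct and so give the cis diol, any trans isomer being removed by crystallisation.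

**Step 2**
Reactants: 3 tert-butyldimethyl(prop-2-ynyloxy)silane; 2 mac diol
Product: 5 (E)-3-(tert-butyldimethylsilyloxy)prop-1-enylboronic acid mac ester, via alkenyl catechol boronate 4 (not isolated)
Conditions: catecholborane (1.1 equiv), THF, 65 °C; then 2, rt; filtration through silica
Reagents that add atoms: catecholborane, B1Oc2ccccc2O1
Why: Syn hydroboration of the terminal alkyne puts boron on the terminal carbon and gives the E alkene, and the labile catechol ester then exchanges with the chelating cis diol (Brown hydroboration followed by transesterification).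

**Step 3**
Reactants: 6 4-bromo-2,6-dimethoxyphenol
Product: 7 (4-bromo-2,6-dimethoxyphenoxy)triisopropylsilane
Conditions: TIPSOTf, 2,6-lutidine, CH2Cl2, 0 °C to rt
Reagents that add atoms: triisopropylsilyl triflate, CC(C)[Si](OS(=O)(=O)C(F)(F)F)(C(C)C)C(C)C
Why: Silylation of a hindered phenol with a silyl triflate gives an aryl silyl ether that withstands t-BuLi, mild base and aqueous acid.

**Step 4**
Reactants: 8 5-hydroxyvanillin (3,4-dihydroxy-5-methoxybenzaldehyde)
Product: 9 3-hydroxy-5-methoxy-4-(methoxymethoxy)benzaldehyde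
Conditions: MOMCl (1.05 equiv), K2CO3 (1.1 equiv), acetone, 0 °C to rt
Reagents that add atoms: chloromethyl methyl ether, COCCl
Why: The hydroxyl para to the formyl group is the more acidic one, so one equivalent of weak base forms that phenoxide selectively and the Williamson alkylation occurs at O-4.

**Step 5**
Reactants: 9 3-hydroxy-5-methoxy-4-(methoxymethoxy)benzaldehyde
Product: 10 5-formyl-3-methoxy-2-(methoxymethoxy)phenyl triflate
Conditions: PhNTf2, Et3N, DMAP (cat.), CH2Cl2, rt
Reagents that add atoms: N-phenylbis(trifluoromethanesulfonimide), O=S(=O)(N(c1ccccc1)S(=O)(=O)C(F)(F)F)C(F)(F)F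
Why: Sulfonylation of the remaining phenol with a mild triflyl donor under basic conditions leaves the MOM acetal and the aldehyde untouched.

**Step 6**
Reactants: 10 5-formyl-3-methoxy-2-(methoxymethoxy)phenyl triflate
Product: 11 5-(1,3-dioxolan-2-yl)-3-methoxy-2-(methoxymethoxy)phenyl triflate
Conditions: TMSOCH2CH2OTMS, TMSOTf (cat.), CH2Cl2, −78 to −20 °C; pyridine quench
Reagents that add atoms: 1,2-bis(trimethylsilyloxy)ethane, C[Si](C)(C)OCCO[Si](C)(C)C
Why: Noyori acetalisation under aprotic conditions at low temperature converts the aryl aldehyde into the dioxolane without cleaving the MOM ether, and the acetal keeps the aldehyde out of the organometallic step.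

**Step 7**
Reactants: 7 (4-bromo-2,6-dimethoxyphenoxy)triisopropylsilane; 5 (E)-3-(tert-butyldimethylsilyloxy)prop-1-enylboronic acid mac ester; 11 5-(1,3-dioxolan-2-yl)-3-methoxy-2-(methoxymethoxy)phenyl triflate
Product: 14 (1S,2R)-3-(tert-butyldimethylsilyloxy)-2-[5-(1,3-dioxolan-2-yl)-3-methoxy-2-(methoxymethoxy)phenyl]-1-[3,5-dimethoxy-4-(triisopropylsilyloxy)phenyl]propylboronic acid mac ester, via aryllithium 12 (not isolated), via lithium boron ate complex 13 (not isolated)
Conditions: 7, t-BuLi (2 equiv), Et2O, −78 °C; 5, −78 °C to rt; solvent switch to THF; then 11, Pd(OAc)2 (5 mol%), (Rp,Rp)-1,1'-bis[bis(4-methoxy-3,5-dimethylphenyl)phosphino]-2,2'-bis[(S)-α-(dimethylamino)benzyl]ferrocene (6 mol%), KOSO2CF3, THF, 60 °C; non-oxidative work-up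
Reagents that add atoms: none
Why: Oxidative addition of triflate 11 to zerovalent palladium gives a cationic arylpalladium species that binds the alkene of ate complex 13; the syringyl group then shifts from boron to C2 anti to the metal while palladium bonds to C3, and reductive elimination joins C3 to C3a. The closest known reaction type is the enantioselective conjunctive (1,2-metallate) cross-coupling of beta-substituted alkenylboron ate complexes with aryl triflates. No ring is closed. The chiral diphosphine selects the alkene face and thereby sets C3 and C2 together, and the anti addition across the E alkene fixes their relative configuration as (1S,2R). The step needs conjunctive coupling to win over direct transmetallation and over beta-hydride or beta-silyloxy elimination from the alkylpalladium intermediate: the hindered mac diol slows transmetallation, the triflate with KOSO2CF3 as bromide scavenger keeps palladium cationic, and the wide-bite-angle ligand speeds reductive elimination. The electron-rich migrating aryl group helps, whereas the ortho-substituted triflate is the point most likely to slow the reaction.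

**Step 8**
Reactants: 14 the (1S,2R)-boronic acid mac ester
Product: 15 (1S,2R)-3-(tert-butyldimethylsilyloxy)-2-[5-(1,3-dioxolan-2-yl)-3-methoxy-2-(methoxymethoxy)phenyl]-1-[3,5-dimethoxy-4-(triisopropylsilyloxy)phenyl]propan-1-ol
Conditions: NaBO3·4H2O, THF/H2O (1:1), rt
Reagents that add atoms: sodium perborate tetrahydrate, O.O.O.O.[Na+].[O-]OB=O
Why: Boronate oxidation, in which the peroxide adds to boron and the benzylic carbon migrates to oxygen with retention, under conditions mild enough for the aryl silyl ether and both acetals.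

**Step 9**
Reactants: 15 the (1S,2R)-propan-1-ol
Product: 17 (2S,3R)-2-[3,5-dimethoxy-4-(triisopropylsilyloxy)phenyl]-3-(hydroxymethyl)-7-methoxy-2,3-dihydrobenzofuran-5-carbaldehyde, via ring-open phenol 16 (not isolated)
Conditions: 3 M aq HCl, THF, 45 °C
Reagents that add atoms: water, O
Why: Aqueous acid removes the MOM group, the dioxolane and the primary silyl ether, and the electron-rich benzylic alcohol ionises to a cation that the freed ring A phenol captures (SN1 etherification, 5-exo closure), with C3 directing the syringyl group trans to CH2OH and reversible ionisation favouring the more stable trans isomer.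

**Step 10**
Reactants: 17 the (2S,3R)-dihydrobenzofuran-5-carbaldehyde
Product: 19 (E)-3-[(2S,3R)-2-[3,5-dimethoxy-4-(triisopropylsilyloxy)phenyl]-3-(hydroxymethyl)-7-methoxy-2,3-dihydrobenzofuran-5-yl]prop-2-enoic acid, via arylidenemalonic acid 18 (not isolated)
Conditions: malonic acid, pyridine, piperidine (cat.), 80 °C; aq HCl work-up
Reagents that add atoms: malonic acid, OC(=O)CC(=O)O
Why: Knoevenagel–Doebner condensation followed by decarboxylation gives the E acrylic acid, while the silyl ether keeps the phenol from opening the C2–O1 bond through a quinone methide in the warm base.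

**Step 11**
Reactants: 19 the silylated acrylic acid
Product: 20 (E)-3-[(2S,3R)-2-(4-hydroxy-3,5-dimethoxyphenyl)-3-(hydroxymethyl)-7-methoxy-2,3-dihydrobenzofuran-5-yl]prop-2-enoic acid (target)
Conditions: Bu4NF, AcOH, THF, 0 °C to rt; dilute aq HCl work-up
Reagents that add atoms: none
Why: Fluoride cleaves the aryl silyl ether, and the acetic acid buffer keeps the phenoxide concentration low so that neither stereocentre is disturbed.

**Compound list**
1 | acenaphthoquinone | O=C1C(=O)c2cccc3cccc1c23 | starting material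
2 | cis-1,2-dimethylacenaphthene-1,2-diol (mac diol) | C[C@]1(O)[C@@](C)(O)c2cccc3cccc1c23 | intermediate
3 | tert-butyldimethyl(prop-2-ynyloxy)silane | C#CCO[Si](C)(C)C(C)(C)C | starting material
4 | 2-[(E)-3-(tert-butyldimethylsilyloxy)prop-1-enyl]-1,3,2-benzodioxaborole | CC(C)(C)[Si](C)(C)OC/C=C/B1Oc2ccccc2O1 | intermediate
5 | (E)-3-(tert-butyldimethylsilyloxy)prop-1-enylboronic acid mac ester | CC(C)(C)[Si](C)(C)OC/C=C/B1O[C@]2(C)c3cccc4cccc(c34)[C@]2(C)O1 | intermediate
6 | 4-bromo-2,6-dimethoxyphenol | COc1cc(Br)cc(OC)c1O | starting material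
7 | (4-bromo-2,6-dimethoxyphenoxy)triisopropylsilane | COc1cc(Br)cc(OC)c1O[Si](C(C)C)(C(C)C)C(C)C | intermediate
8 | 5-hydroxyvanillin | COc1cc(C=O)cc(O)c1O | starting material
9 | 3-hydroxy-5-methoxy-4-(methoxymethoxy)benzaldehyde | COCOc1c(O)cc(C=O)cc1OC | intermediate
10 | 5-formyl-3-methoxy-2-(methoxymethoxy)phenyl triflate | COCOc1c(OC)cc(C=O)cc1OS(=O)(=O)C(F)(F)F | intermediate
11 | 5-(1,3-dioxolan-2-yl)-3-methoxy-2-(methoxymethoxy)phenyl triflate | COCOc1c(OC)cc(C2OCCO2)cc1OS(=O)(=O)C(F)(F)F | intermediate
12 | 3,5-dimethoxy-4-(triisopropylsilyloxy)phenyllithium | [Li]c1cc(OC)c(O[Si](C(C)C)(C(C)C)C(C)C)c(OC)c1 | intermediate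
13 | lithium aryl(alkenyl)borate of the mac diol (ate complex of 5 with 12) | [Li+].CC(C)(C)[Si](C)(C)OC/C=C/[B-]1(c2cc(OC)c(O[Si](C(C)C)(C(C)C)C(C)C)c(OC)c2)O[C@]3(C)c4cccc5cccc(c45)[C@]3(C)O1 | intermediate
14 | (1S,2R)-3-(tert-butyldimethylsilyloxy)-2-[5-(1,3-dioxolan-2-yl)-3-methoxy-2-(methoxymethoxy)phenyl]-1-[3,5-dimethoxy-4-(triisopropylsilyloxy)phenyl]propylboronic acid mac ester | COc1cc([C@@H](B2O[C@]3(C)c4cccc5cccc(c45)[C@]3(C)O2)[C@@H](CO[Si](C)(C)C(C)(C)C)c6cc(C7OCCO7)cc(OC)c6OCOC)cc(OC)c1O[Si](C(C)C)(C(C)C)C(C)C | intermediate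
15 | (1S,2R)-3-(tert-butyldimethylsilyloxy)-2-[5-(1,3-dioxolan-2-yl)-3-methoxy-2-(methoxymethoxy)phenyl]-1-[3,5-dimethoxy-4-(triisopropylsilyloxy)phenyl]propan-1-ol | COc1cc([C@@H](O)[C@@H](CO[Si](C)(C)C(C)(C)C)c2cc(C3OCCO3)cc(OC)c2OCOC)cc(OC)c1O[Si](C(C)C)(C(C)C)C(C)C | intermediate
16 | 3-[(1S,2R)-1,3-dihydroxy-1-[3,5-dimethoxy-4-(triisopropylsilyloxy)phenyl]propan-2-yl]-4-hydroxy-5-methoxybenzaldehyde | COc1cc([C@@H](O)[C@@H](CO)c2cc(C=O)cc(OC)c2O)cc(OC)c1O[Si](C(C)C)(C(C)C)C(C)C | intermediate
17 | (2S,3R)-2-[3,5-dimethoxy-4-(triisopropylsilyloxy)phenyl]-3-(hydroxymethyl)-7-methoxy-2,3-dihydrobenzofuran-5-carbaldehyde | COc1cc([C@H]2Oc3c(OC)cc(C=O)cc3[C@@H]2CO)cc(OC)c1O[Si](C(C)C)(C(C)C)C(C)C | intermediate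
18 | 2-[[(2S,3R)-2-[3,5-dimethoxy-4-(triisopropylsilyloxy)phenyl]-3-(hydroxymethyl)-7-methoxy-2,3-dihydrobenzofuran-5-yl]methylidene]malonic acid | COc1cc([C@H]2Oc3c(OC)cc(C=C(C(=O)O)C(=O)O)cc3[C@@H]2CO)cc(OC)c1O[Si](C(C)C)(C(C)C)C(C)C | intermediate
19 | (E)-3-[(2S,3R)-2-[3,5-dimethoxy-4-(triisopropylsilyloxy)phenyl]-3-(hydroxymethyl)-7-methoxy-2,3-dihydrobenzofuran-5-yl]prop-2-enoic acid | COc1cc([C@H]2Oc3c(OC)cc(/C=C/C(=O)O)cc3[C@@H]2CO)cc(OC)c1O[Si](C(C)C)(C(C)C)C(C)C | intermediate
20 | (E)-3-[(2S,3R)-2-(4-hydroxy-3,5-dimethoxyphenyl)-3-(hydroxymethyl)-7-methoxy-2,3-dihydrobenzofuran-5-yl]prop-2-enoic acid | COc1cc([C@H]2Oc3c(OC)cc(/C=C/C(=O)O)cc3[C@@H]2CO)cc(OC)c1O | target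

**Totals**
Total step count: 11. Longest linear sequence: 8 steps (steps 4 to 11, from 8).

**Steps most likely to fail**

Step 7. The palladium intermediate may leak into direct Suzuki coupling, the ortho-substituted arylpalladium may bind the hindered alkene too slowly, the alkylpalladium species may undergo beta-elimination, or the facial selectivity may be poor. The fallback sets the aryl-bearing centre with a chiral auxiliary instead; it sets out from 11 and 7 and returns at 17.
- Triflate 11 is coupled with the Reformatsky reagent BrZnCH2CO2Et (Pd2(dba)3, XPhos, THF, 60 °C, Negishi-type) to give ethyl 2-[5-(1,3-dioxolan-2-yl)-3-methoxy-2-(methoxymethoxy)phenyl]acetate F1.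
- LiOH in THF/H2O gives the arylacetic acid F2.
- Pivaloyl chloride and Et3N, then (S)-4-benzyloxazolidin-2-one and LiCl, give the N-arylacetyl oxazolidinone F3.
- Bromide 7 is lithiated (t-BuLi, Et2O, −78 °C) and formylated with DMF to 3,5-dimethoxy-4-(triisopropylsilyloxy)benzaldehyde F4.
- The boron aldol of F3 with F4 (Bu2BOTf, i-Pr2NEt, CH2Cl2, −78 to 0 °C) should give the syn adduct F5, the auxiliary fixing the carbon that becomes C3.
- LiBH4 (THF, MeOH, 0 °C) removes the auxiliary and gives the (1S,2R)-1,3-diol F6, the desilylated counterpart of 15, which is submitted to the conditions of step 9 to give 17.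

Step 9. The benzylic alcohol may ionise while the ring A oxygen is still protected, which opens the way to elimination toward a stilbene (erasing C3), to loss of formaldehyde from C3, or to trapping of released formaldehyde by the 1,3-diol. The fallback reverses the order of events so that strong acid acts while no benzylic alcohol exists; it sets out from 14 and returns at 17.
- Boronate 14, whose C–B bond tolerates aqueous acid, is treated with 3 M aq HCl in THF to give the deprotected phenolic hydroxy aldehyde boronate F7.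
- Anhydrous trimethylamine N-oxide (THF, 60 °C) oxidises the C–B bond with retention and without Dakin oxidation of the aldehyde, giving the ring-open phenol 16, which is now isolated.
- Catalytic TsOH·H2O (CH2Cl2, 0 °C) then closes the ring in the presence of the internal nucleophile to give 17.

Step 2. Hydroboration of the propargylic ether may be incompletely regioselective, or the exchange of the catechol ester for the hindered diol may stall. The fallback goes through the free boronic acid; it sets out from 3 and returns at 5.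
- Alkyne 3 is hydroborated with pinacolborane (Cp2Zr(H)Cl cat., Et3N cat., CH2Cl2, rt) to the pinacol ester F8.
- NaIO4 and NH4OAc in acetone/H2O cleave the pinacol to give (E)-3-(tert-butyldimethylsilyloxy)prop-1-enylboronic acid F9.
- F9 is condensed with diol 2 (MgSO4, CH2Cl2, rt) to give 5.

**Further compounds**
F1 | step 7 | ethyl 2-[5-(1,3-dioxolan-2-yl)-3-methoxy-2-(methoxymethoxy)phenyl]acetate | CCOC(=O)Cc1cc(C2OCCO2)cc(OC)c1OCOC
F2 | step 7 | 2-[5-(1,3-dioxolan-2-yl)-3-methoxy-2-(methoxymethoxy)phenyl]acetic acid | OC(=O)Cc1cc(C2OCCO2)cc(OC)c1OCOC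
F3 | step 7 | (S)-4-benzyl-3-[2-[5-(1,3-dioxolan-2-yl)-3-methoxy-2-(methoxymethoxy)phenyl]acetyl]oxazolidin-2-one | O=C(Cc1cc(C2OCCO2)cc(OC)c1OCOC)N3[C@@H](Cc4ccccc4)COC3=O
F4 | step 7 | 3,5-dimethoxy-4-(triisopropylsilyloxy)benzaldehyde | COc1cc(C=O)cc(OC)c1O[Si](C(C)C)(C(C)C)C(C)C
F5 | step 7 | (S)-4-benzyl-3-[(2S,3S)-2-[5-(1,3-dioxolan-2-yl)-3-methoxy-2-(methoxymethoxy)phenyl]-3-hydroxy-3-[3,5-dimethoxy-4-(triisopropylsilyloxy)phenyl]propanoyl]oxazolidin-2-one | COc1cc([C@@H](O)[C@@H](C(=O)N2[C@@H](Cc3ccccc3)COC2=O)c4cc(C5OCCO5)cc(OC)c4OCOC)cc(OC)c1O[Si](C(C)C)(C(C)C)C(C)C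
F6 | step 7 | (1S,2R)-2-[5-(1,3-dioxolan-2-yl)-3-methoxy-2-(methoxymethoxy)phenyl]-1-[3,5-dimethoxy-4-(triisopropylsilyloxy)phenyl]propane-1,3-diol | COc1cc([C@@H](O)[C@@H](CO)c2cc(C3OCCO3)cc(OC)c2OCOC)cc(OC)c1O[Si](C(C)C)(C(C)C)C(C)C
F7 | step 9 | (1S,2R)-2-(5-formyl-2-hydroxy-3-methoxyphenyl)-3-hydroxy-1-[3,5-dimethoxy-4-(triisopropylsilyloxy)phenyl]propylboronic acid mac ester | COc1cc([C@@H](B2O[C@]3(C)c4cccc5cccc(c45)[C@]3(C)O2)[C@@H](CO)c6cc(C=O)cc(OC)c6O)cc(OC)c1O[Si](C(C)C)(C(C)C)C(C)C
F8 | step 2 | (E)-3-(tert-butyldimethylsilyloxy)prop-1-enylboronic acid pinacol ester | CC1(C)OB(/C=C/CO[Si](C)(C)C(C)(C)C)OC1(C)C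
F9 | step 2 | (E)-3-(tert-butyldimethylsilyloxy)prop-1-enylboronic acid | OB(O)/C=C/CO[Si](C)(C)C(C)(C)C
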